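The plan hinges on the 2,5-dihydrofuran ring (O, C2, C1, C15, C16) fused to the fourteen-membered carbocycle. Its O–C2 bond is allylic to C1=C15, and C15 already holds the C16H2–O arm, so returning the oxygen from C2 to C15 reveals a C15–C16 epoxide attached to a C1=C2 alkene. In the forward sense, one copper-catalysed 1,3-oxygen shift should make the C2–O bond, close the dihydrofuran, shift the olefin to C1=C15 and hand the Sharpless-derived C15 configuration to C2. The precursor is a silyl-protected, 2,2-disubstituted dienyl oxirane with C3 cis to C14. Two sulfone alkylations with a geraniol-derived epoxide (C13–C14, then ring-closing C5–C6) finish the skeleton.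

Key step: step 10

Numbering: target numbering throughout (carbocycle C1–C14 with C1 the ring-fusion olefinic carbon and C2 the OCH; C15 bears C17H2O; C16 is the ring OCH2); the target is (2R,3E,7R,8R,11E).
Assumption: the oxygen shift of step 10 is taken to be suprafacial; should it prove antarafacial, L-(+)-diethyl tartrate in step 8 gives the enantiomeric oxirane and hence the same (2R) product.

Step 1
Reactants: 1 propargyl alcohol
Product: 3 (E)-3-iodo-2-methylprop-2-en-1-ol, via alkenylalane 2 (not isolated)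
Conditions: AlMe3 (3 equiv), Cp2ZrCl2 (0.25 equiv), CH2Cl2, 0 °C to rt; then I2, THF, −30 to 0 °C
Reagents that add atoms: trimethylaluminium, C[Al](C)C; iodine, II
Why: Zirconium-catalysed carboalumination (Negishi) adds methyl and aluminium syn across the alkyne with aluminium at the terminus, and iodinolysis with retention should give the E iodide (iodine trans to CH2OH).

Step 2
Reactants: 3 (E)-3-iodo-2-methylprop-2-en-1-ol
Product: 4 tert-butyl{[(E)-3-iodo-2-methylprop-2-enyl]oxy}dimethylsilane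
Conditions: t-BuMe2SiCl, imidazole, CH2Cl2, 0 °C to rt
Reagents that add atoms: tert-butyldimethylsilyl chloride, CC(C)(C)[Si](C)(C)Cl
Why: Silyl ether formation masks the C5 oxygen with the group that is later removed together with the C6 silyl ether (step 18).

Step 3
Reactants: 4 tert-butyl{[(E)-3-iodo-2-methylprop-2-enyl]oxy}dimethylsilane; 5 methyl propiolate
Product: 6 methyl (E)-6-[(tert-butyldimethylsilyl)oxy]-5-methylhex-4-en-2-ynoate
Conditions: PdCl2(PPh3)2 (3 mol%), CuI (6 mol%), K2CO3, THF, 45 °C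
Reagents that add atoms: none
Why: Sonogashira coupling of the alkenyl iodide proceeds with retention of the E geometry, and carbonate in place of an amine base avoids conjugate addition to the propiolate.

Step 4
Reactants: 6 methyl (E)-6-[(tert-butyldimethylsilyl)oxy]-5-methylhex-4-en-2-ynoate
Product: 7 methyl (2E,4E)-6-[(tert-butyldimethylsilyl)oxy]-5-methyl-2-(tributylstannyl)hexa-2,4-dienoate
Conditions: Bu3SnH (1.2 equiv), Pd(PPh3)4 (2 mol%), THF, 0 °C
Reagents that add atoms: tributyltin hydride, CCCC[SnH](CCCC)CCCC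
Why: Palladium-catalysed syn-hydrostannation of an ynoate, in which the ester polarises the alkyne so that hydride goes to C2 and tin to C1; this fixes the regiochemistry and the C1=C2 geometry (C3 cis to the ester carbon C14), which a plain propargylic ether next to the cis-methyl alkenyl group would not do reliably.

Step 5
Reactants: 7 methyl (2E,4E)-6-[(tert-butyldimethylsilyl)oxy]-5-methyl-2-(tributylstannyl)hexa-2,4-dienoate
Product: 8 (2E,4E)-6-[(tert-butyldimethylsilyl)oxy]-5-methyl-2-(tributylstannyl)hexa-2,4-dien-1-ol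
Conditions: i-Bu2AlH (2.5 equiv), CH2Cl2, −78 °C; aq. potassium sodium tartrate
Reagents that add atoms: none
Why: Hydride 1,2-reduction of the enoate gives the C14 allylic alcohol and leaves the alkenylstannane and the silyl ether untouched.

Step 6
Reactants: 8 (2E,4E)-6-[(tert-butyldimethylsilyl)oxy]-5-methyl-2-(tributylstannyl)hexa-2,4-dien-1-ol
Product: 9 (2E,4E)-6-[(tert-butyldimethylsilyl)oxy]-5-methyl-2-(tributylstannyl)-1-[(triethylsilyl)oxy]hexa-2,4-diene
Conditions: Et3SiCl, imidazole, CH2Cl2, 0 °C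
Reagents that add atoms: triethylsilyl chloride, CC[Si](Cl)(CC)CC
Why: Silylation gives C14 the most labile silyl group because it is unmasked first after the key step; a silyl ether is preferred to an oxidatively removable benzyl-type ether because a quinone oxidant would attack the doubly allylic C2–H of the later dihydrofuran.

Step 7
Reactants: 9 (2E,4E)-6-[(tert-butyldimethylsilyl)oxy]-5-methyl-2-(tributylstannyl)-1-[(triethylsilyl)oxy]hexa-2,4-diene; 10 2-bromoprop-2-en-1-ol
Product: 11 (3Z,5E)-7-[(tert-butyldimethylsilyl)oxy]-6-methyl-2-methylidene-3-{[(triethylsilyl)oxy]methyl}hepta-3,5-dien-1-ol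
Conditions: Pd2(dba)3 (5 mol%), AsPh3 (20 mol%), CuI (20 mol%), NMP, 50 °C
Reagents that add atoms: none
Why: Copper-assisted Stille coupling of the hindered alkenylstannane with the alkenyl bromide forms the C1–C15 bond with retention at both partners and without fluoride, so the silyl ethers survive.

Step 8
Reactants: 11 (3Z,5E)-7-[(tert-butyldimethylsilyl)oxy]-6-methyl-2-methylidene-3-{[(triethylsilyl)oxy]methyl}hepta-3,5-dien-1-ol
Product: 12 [(2R)-2-{(2E,4E)-6-[(tert-butyldimethylsilyl)oxy]-5-methyl-1-[(triethylsilyl)oxy]hexa-2,4-dien-2-yl}oxiran-2-yl]methanol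
Conditions: Ti(OiPr)4 (10 mol%), D-(−)-diethyl tartrate (12 mol%), t-BuOOH (1.5 equiv), 4 Å MS, CH2Cl2, −25 °C
Reagents that add atoms: tert-butyl hydroperoxide, CC(C)(C)OO
Why: Sharpless asymmetric epoxidation is confined to the olefin of the free allylic alcohol (C15=C16), and the D-(−)-tartrate should deliver oxygen to the face that gives the (R)-2-substituted glycidol, which sets C15.

Step 9
Reactants: 12 [(2R)-2-{(2E,4E)-6-[(tert-butyldimethylsilyl)oxy]-5-methyl-1-[(triethylsilyl)oxy]hexa-2,4-dien-2-yl}oxiran-2-yl]methanol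
Product: 13 tert-butyl{[(2S)-2-{(2E,4E)-6-[(tert-butyldimethylsilyl)oxy]-5-methyl-1-[(triethylsilyl)oxy]hexa-2,4-dien-2-yl}oxiran-2-yl]methoxy}diphenylsilane
Conditions: t-BuPh2SiCl, imidazole, DMF, 0 °C
Reagents that add atoms: tert-butyldiphenylsilyl chloride, CC(C)(C)[Si](Cl)(c1ccccc1)c1ccccc1
Why: Neutral silylation of the primary alcohol installs a bulky, weakly nucleophilic ether, so the C17 oxygen cannot take part when C15 ionises in the next step (the descriptor changes to S only because the priorities change).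

Step 10
Reactants: 13 tert-butyl{[(2S)-2-{(2E,4E)-6-[(tert-butyldimethylsilyl)oxy]-5-methyl-1-[(triethylsilyl)oxy]hexa-2,4-dien-2-yl}oxiran-2-yl]methoxy}diphenylsilane
Product: 14 (2R)-2-{(E)-3-[(tert-butyldimethylsilyl)oxy]-2-methylprop-1-enyl}-4-{[(tert-butyldiphenylsilyl)oxy]methyl}-3-{[(triethylsilyl)oxy]methyl}-2,5-dihydrofuran
Conditions: Cu(hfacac)2 (5 mol%), toluene, 80 °C
Reagents that add atoms: none
Why: The divalent copper complex copper bis(hexafluoroacetylacetonate) should loosen the tertiary, doubly allylic C15–O bond to a tight alkoxide/pentadienyl-cation pair, and the oxygen, still tied to C16, re-bonds at C2 while the double bond moves to C1=C15, a strain-driven formal 1,3-oxygen shift. The closest known reaction is the copper-catalysed ring expansion of vinyl oxiranes to 2,5-dihydrofurans; the relay of configuration from a quaternary oxirane carbon across a dienyl unit is not established and is argued here from the mechanism. The one ring closed, the dihydrofuran, forms by 5-endo collapse of the oxygen onto C2 (new C2–O bond). The new C2 centre is governed by the C15 configuration together with the C1=C2 geometry: because the small C2–H and not C3 points toward the oxirane (C3 is cis to C14), only the rotamer with C16 next to C2 can close, and the oxygen should re-attach to the face of the π system from which it departs, giving (2R). The step needs closure at C2 and not at C4 and no escape of the ion pair; the five-membered transition state is favoured over the seven-membered one, and the non-polar medium, the bulky silyl ethers and the absence of any second oxirane at this stage keep competing nucleophiles and ionisable sites away.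

Step 11
Reactants: 14 (2R)-2-{(E)-3-[(tert-butyldimethylsilyl)oxy]-2-methylprop-1-enyl}-4-{[(tert-butyldiphenylsilyl)oxy]methyl}-3-{[(triethylsilyl)oxy]methyl}-2,5-dihydrofuran
Product: 15 [(2R)-2-{(E)-3-[(tert-butyldimethylsilyl)oxy]-2-methylprop-1-enyl}-4-{[(tert-butyldiphenylsilyl)oxy]methyl}-2,5-dihydrofuran-3-yl]methanol
Conditions: HF·pyridine, pyridine, THF, 0 °C
Reagents that add atoms: none
Why: Buffered fluoride desilylation removes the primary triethylsilyl ether much faster than the TBS and TBDPS ethers (graded silyl lability), so only the C14 hydroxyl is freed and no acid meets the doubly allylic ether.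

Step 12
Reactants: 15 [(2R)-2-{(E)-3-[(tert-butyldimethylsilyl)oxy]-2-methylprop-1-enyl}-4-{[(tert-butyldiphenylsilyl)oxy]methyl}-2,5-dihydrofuran-3-yl]methanol
Product: 16 (2R)-3-(bromomethyl)-2-{(E)-3-[(tert-butyldimethylsilyl)oxy]-2-methylprop-1-enyl}-4-{[(tert-butyldiphenylsilyl)oxy]methyl}-2,5-dihydrofuran
Conditions: CBr4, PPh3, CH2Cl2, 0 °C
Reagents that add atoms: carbon tetrabromide, BrC(Br)(Br)Br
Why: Appel bromination converts the primary allylic alcohol into the C14 bromide under neutral conditions that spare the silyl ethers and the dihydrofuran.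

Step 13
Reactants: 17 geraniol
Product: 18 [(2R,3R)-3-methyl-3-(4-methylpent-3-enyl)oxiran-2-yl]methanol
Conditions: Ti(OiPr)4 (5 mol%), D-(−)-diethyl tartrate (7.5 mol%), t-BuOOH, 4 Å MS, CH2Cl2, −20 °C
Reagents that add atoms: tert-butyl hydroperoxide, CC(C)(C)OO
Why: Sharpless asymmetric epoxidation touches only the allylic alcohol olefin, and the D-(−)-tartrate should give the (2R,3R)-epoxide, which is C7 and C8 of the target.

Step 14
Reactants: 18 [(2R,3R)-3-methyl-3-(4-methylpent-3-enyl)oxiran-2-yl]methanol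
Product: 19 tert-butyldimethyl{[(2R,3R)-3-methyl-3-(4-methylpent-3-enyl)oxiran-2-yl]methoxy}silane
Conditions: t-BuMe2SiCl, imidazole, CH2Cl2, 0 °C to rt
Reagents that add atoms: tert-butyldimethylsilyl chloride, CC(C)(C)[Si](C)(C)Cl
Why: Silyl ether formation protects the C6 hydroxyl with the same group as C5, so that both are removed in one operation later.

Step 15
Reactants: 19 tert-butyldimethyl{[(2R,3R)-3-methyl-3-(4-methylpent-3-enyl)oxiran-2-yl]methoxy}silane
Product: 20 (E)-5-[(2R,3R)-3-{[(tert-butyldimethylsilyl)oxy]methyl}-2-methyloxiran-2-yl]-2-methylpent-2-en-1-ol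
Conditions: SeO2 (0.5 equiv), t-BuOOH (3 equiv), CH2Cl2, 0 °C to rt
Reagents that add atoms: selenium dioxide, O=[Se]=O; tert-butyl hydroperoxide (terminal oxidant), CC(C)(C)OO
Why: Selenium dioxide allylic oxidation (ene reaction, then 2,3-sigmatropic shift) of a gem-dimethyl olefin attacks the E methyl group and should give the E allylic alcohol that becomes C13.

Step 16
Reactants: 20 (E)-5-[(2R,3R)-3-{[(tert-butyldimethylsilyl)oxy]methyl}-2-methyloxiran-2-yl]-2-methylpent-2-en-1-ol
Product: 22 tert-butyldimethyl{[(2R,3R)-3-methyl-3-[(E)-4-methyl-5-(phenylsulfonyl)pent-3-enyl]oxiran-2-yl]methoxy}silane, via allylic chloride 21 (not isolated)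
Conditions: NCS, Me2S, CH2Cl2, −20 to 0 °C; then PhSO2Na, Bu4NI (cat.), DMF, rt
Reagents that add atoms: sodium benzenesulfinate, [Na+].[O-]S(=O)c1ccccc1
Why: Corey–Kim chlorination of the allylic alcohol under neutral conditions, then SN2 displacement by sulfinate at sulfur, should give the E allylic sulfone without touching the epoxide.

Step 17
Reactants: 22 tert-butyldimethyl{[(2R,3R)-3-methyl-3-[(E)-4-methyl-5-(phenylsulfonyl)pent-3-enyl]oxiran-2-yl]methoxy}silane; 16 (2R)-3-(bromomethyl)-2-{(E)-3-[(tert-butyldimethylsilyl)oxy]-2-methylprop-1-enyl}-4-{[(tert-butyldiphenylsilyl)oxy]methyl}-2,5-dihydrofuran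
Product: 24 C13–C14-linked seco compound (dihydrofuran of 16 carrying at C14 the C13-phenylsulfonyl chain of 22; C5 and C6 as TBS ethers), via lithiated sulfone 23 (not isolated)
Conditions: n-BuLi (1.05 equiv), THF, −78 °C; then 16, −78 to −40 °C
Reagents that add atoms: none
Why: Alkylation of the sulfonyl-stabilised allylic carbanion at its α-carbon by the primary allylic bromide (SN2) forms the C13–C14 bond; the carbanion cannot reach its own epoxide across the E olefin, and the C13 epimer mixture is of no consequence.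

Step 18
Reactants: 24 C13–C14-linked seco compound
Product: 25 C5,C6-diol (24 with both TBS ethers removed)
Conditions: HF·pyridine, pyridine, THF, 0 °C to rt
Reagents that add atoms: none
Why: Buffered fluoride cleavage removes the two primary TBS ethers and leaves the more robust TBDPS ether and the trisubstituted epoxide intact.

Step 19
Reactants: 25 C5,C6-diol
Product: 27 bis-sulfone seco alcohol (phenylsulfonyl at C5 and C13; free C6 hydroxyl), via C5 chloride 26 (not isolated)
Conditions: NCS, Me2S, CH2Cl2, −20 to 0 °C; then PhSO2Na, Bu4NI (cat.), DMF, rt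
Reagents that add atoms: sodium benzenesulfinate, [Na+].[O-]S(=O)c1ccccc1
Why: The Corey–Kim reagent converts allylic alcohols into chlorides while a saturated primary alcohol is returned on work-up, so only C5 is activated and then displaced by sulfinate (SN2), leaving the C6 hydroxyl free.

Step 20
Reactants: 27 bis-sulfone seco alcohol
Product: 30 macrocyclic bis-sulfone (fourteen-membered ring fused to the dihydrofuran; phenylsulfonyl at C5 and C13; C17 OTBDPS), via triflate 28 (not isolated), via lithiated sulfone 29 (not isolated)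
Conditions: Tf2O, 2,6-lutidine, CH2Cl2, −78 °C; then LiN(SiMe3)2 (1.0 equiv), THF, 0.002 M, −78 °C
Reagents that add atoms: none
Why: Intramolecular SN2 alkylation of the C5 sulfonyl carbanion by the primary C6 triflate closes the fourteen-membered ring through the C5–C6 bond; it should be fast at −78 °C under high dilution because the primary C5–H2 is deprotonated before the hindered C13–H, and one equivalent of base leaves none to attack the γ,δ-epoxy sulfone formed.

Step 21
Reactants: 30 macrocyclic bis-sulfone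
Product: 31 O-TBDPS-deacetyl-lobophynin B
Conditions: PdCl2(dppp) (10 mol%), LiBHEt3, THF, −20 to 0 °C
Reagents that add atoms: none
Why: Palladium-catalysed hydride reduction of allylic sulfones (reductive desulfonylation via π-allylpalladium hydrides) should remove both sulfonyl groups at low temperature, returning the trisubstituted olefins in place and E before the hydride opens the trisubstituted epoxide.

Step 22
Reactants: 31 O-TBDPS-deacetyl-lobophynin B
Product: 33 lobophynin B, via alcohol 32 (not isolated)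
Conditions: Bu4NF, THF, 0 °C; then Ac2O, Et3N, DMAP, rt
Reagents that add atoms: acetic anhydride, CC(=O)OC(C)=O
Why: Fluoride desilylation followed by esterification of the primary allylic alcohol in the same flask gives the acetate without acid, which the epoxide and the doubly allylic ether would not tolerate.

Compound list
1 | propargyl alcohol | C#CCO | starting material
2 | dimethylaluminium (E)-3-(dimethylalumanyl)-2-methylprop-2-en-1-olate (alkenylalane) | C[Al](C)OC/C(C)=C/[Al](C)C | intermediate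
3 | (E)-3-iodo-2-methylprop-2-en-1-ol | OC/C(C)=C/I | intermediate
4 | tert-butyl{[(E)-3-iodo-2-methylprop-2-enyl]oxy}dimethylsilane | CC(C)(C)[Si](C)(C)OC/C(C)=C/I | intermediate
5 | methyl propiolate | C#CC(=O)OC | starting material
6 | methyl (E)-6-[(tert-butyldimethylsilyl)oxy]-5-methylhex-4-en-2-ynoate | COC(=O)C#C/C=C(C)/CO[Si](C)(C)C(C)(C)C | intermediate
7 | methyl (2E,4E)-6-[(tert-butyldimethylsilyl)oxy]-5-methyl-2-(tributylstannyl)hexa-2,4-dienoate | CCCC[Sn](CCCC)(CCCC)/C(C(=O)OC)=C/C=C(C)/CO[Si](C)(C)C(C)(C)C | intermediate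
8 | (2E,4E)-6-[(tert-butyldimethylsilyl)oxy]-5-methyl-2-(tributylstannyl)hexa-2,4-dien-1-ol | CCCC[Sn](CCCC)(CCCC)/C(CO)=C/C=C(C)/CO[Si](C)(C)C(C)(C)C | intermediate
9 | (2E,4E)-6-[(tert-butyldimethylsilyl)oxy]-5-methyl-2-(tributylstannyl)-1-[(triethylsilyl)oxy]hexa-2,4-diene | CCCC[Sn](CCCC)(CCCC)/C(CO[Si](CC)(CC)CC)=C/C=C(C)/CO[Si](C)(C)C(C)(C)C | intermediate
10 | 2-bromoprop-2-en-1-ol | OCC(Br)=C | starting material
11 | (3Z,5E)-7-[(tert-butyldimethylsilyl)oxy]-6-methyl-2-methylidene-3-{[(triethylsilyl)oxy]methyl}hepta-3,5-dien-1-ol (C3 cis to C14 on C1=C2) | OCC(=C)/C(CO[Si](CC)(CC)CC)=C/C=C(C)/CO[Si](C)(C)C(C)(C)C | intermediate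
12 | [(2R)-2-{(2E,4E)-6-[(tert-butyldimethylsilyl)oxy]-5-methyl-1-[(triethylsilyl)oxy]hexa-2,4-dien-2-yl}oxiran-2-yl]methanol | CC(C)(C)[Si](C)(C)OC/C(C)=C/C=C(\CO[Si](CC)(CC)CC)[C@@]1(CO)CO1 | intermediate
13 | tert-butyl{[(2S)-2-{(2E,4E)-6-[(tert-butyldimethylsilyl)oxy]-5-methyl-1-[(triethylsilyl)oxy]hexa-2,4-dien-2-yl}oxiran-2-yl]methoxy}diphenylsilane (key-step precursor) | CC(C)(C)[Si](C)(C)OC/C(C)=C/C=C(\CO[Si](CC)(CC)CC)[C@@]1(CO[Si](c2ccccc2)(c2ccccc2)C(C)(C)C)CO1 | intermediate
14 | (2R)-2-{(E)-3-[(tert-butyldimethylsilyl)oxy]-2-methylprop-1-enyl}-4-{[(tert-butyldiphenylsilyl)oxy]methyl}-3-{[(triethylsilyl)oxy]methyl}-2,5-dihydrofuran (key-step product) | CC(C)(C)[Si](c1ccccc1)(c1ccccc1)OCC1=C(CO[Si](CC)(CC)CC)[C@@H](/C=C(C)/CO[Si](C)(C)C(C)(C)C)OC1 | intermediate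
15 | [(2R)-2-{(E)-3-[(tert-butyldimethylsilyl)oxy]-2-methylprop-1-enyl}-4-{[(tert-butyldiphenylsilyl)oxy]methyl}-2,5-dihydrofuran-3-yl]methanol | CC(C)(C)[Si](c1ccccc1)(c1ccccc1)OCC1=C(CO)[C@@H](/C=C(C)/CO[Si](C)(C)C(C)(C)C)OC1 | intermediate
16 | (2R)-3-(bromomethyl)-2-{(E)-3-[(tert-butyldimethylsilyl)oxy]-2-methylprop-1-enyl}-4-{[(tert-butyldiphenylsilyl)oxy]methyl}-2,5-dihydrofuran | CC(C)(C)[Si](c1ccccc1)(c1ccccc1)OCC1=C(CBr)[C@@H](/C=C(C)/CO[Si](C)(C)C(C)(C)C)OC1 | intermediate
17 | geraniol | CC(C)=CCC/C(C)=C/CO | starting material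
18 | [(2R,3R)-3-methyl-3-(4-methylpent-3-enyl)oxiran-2-yl]methanol | CC(C)=CCC[C@@]1(C)O[C@@H]1CO | intermediate
19 | tert-butyldimethyl{[(2R,3R)-3-methyl-3-(4-methylpent-3-enyl)oxiran-2-yl]methoxy}silane | CC(C)=CCC[C@@]1(C)O[C@@H]1CO[Si](C)(C)C(C)(C)C | intermediate
20 | (E)-5-[(2R,3R)-3-{[(tert-butyldimethylsilyl)oxy]methyl}-2-methyloxiran-2-yl]-2-methylpent-2-en-1-ol | OC/C(C)=C/CC[C@@]1(C)O[C@@H]1CO[Si](C)(C)C(C)(C)C | intermediate
21 | tert-butyl{[(2R,3R)-3-[(E)-5-chloro-4-methylpent-3-enyl]-3-methyloxiran-2-yl]methoxy}dimethylsilane | ClC/C(C)=C/CC[C@@]1(C)O[C@@H]1CO[Si](C)(C)C(C)(C)C | intermediate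
22 | tert-butyldimethyl{[(2R,3R)-3-methyl-3-[(E)-4-methyl-5-(phenylsulfonyl)pent-3-enyl]oxiran-2-yl]methoxy}silane | O=S(=O)(C/C(C)=C/CC[C@@]1(C)O[C@@H]1CO[Si](C)(C)C(C)(C)C)c1ccccc1 | intermediate
23 | C13-lithio derivative of 22 | [Li]C(/C(C)=C/CC[C@@]1(C)O[C@@H]1CO[Si](C)(C)C(C)(C)C)S(=O)(=O)c1ccccc1 | intermediate
24 | C13–C14-linked seco compound: (2R)-dihydrofuran with C14H2–C13H(SO2Ph) (both C13 epimers), E-C11=C12, (7R,8R)-epoxide, TBS ethers at C5 and C6, TBDPS ether at C17 | CC(C)(C)[Si](c1ccccc1)(c1ccccc1)OCC1=C(CC(/C(C)=C/CC[C@@]2(C)O[C@@H]2CO[Si](C)(C)C(C)(C)C)S(=O)(=O)c2ccccc2)[C@@H](/C=C(C)/CO[Si](C)(C)C(C)(C)C)OC1 | intermediate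
25 | C5,C6-diol: 24 with free hydroxyls at C5 and C6 | CC(C)(C)[Si](c1ccccc1)(c1ccccc1)OCC1=C(CC(/C(C)=C/CC[C@@]2(C)O[C@@H]2CO)S(=O)(=O)c2ccccc2)[C@@H](/C=C(C)/CO)OC1 | intermediate
26 | C5 allylic chloride: 25 with Cl in place of the C5 hydroxyl | CC(C)(C)[Si](c1ccccc1)(c1ccccc1)OCC1=C(CC(/C(C)=C/CC[C@@]2(C)O[C@@H]2CO)S(=O)(=O)c2ccccc2)[C@@H](/C=C(C)/CCl)OC1 | intermediate
27 | bis-sulfone seco alcohol: phenylsulfonyl at C5 (E-C3=C4) and at C13, free C6 hydroxyl | CC(C)(C)[Si](c1ccccc1)(c1ccccc1)OCC1=C(CC(/C(C)=C/CC[C@@]2(C)O[C@@H]2CO)S(=O)(=O)c2ccccc2)[C@@H](/C=C(C)/CS(=O)(=O)c2ccccc2)OC1 | intermediate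
28 | C6 trifluoromethanesulfonate of 27 | CC(C)(C)[Si](c1ccccc1)(c1ccccc1)OCC1=C(CC(/C(C)=C/CC[C@@]2(C)O[C@@H]2COS(=O)(=O)C(F)(F)F)S(=O)(=O)c2ccccc2)[C@@H](/C=C(C)/CS(=O)(=O)c2ccccc2)OC1 | intermediate
29 | C5-lithio derivative of 28 | CC(C)(C)[Si](c1ccccc1)(c1ccccc1)OCC1=C(CC(/C(C)=C/CC[C@@]2(C)O[C@@H]2COS(=O)(=O)C(F)(F)F)S(=O)(=O)c2ccccc2)[C@@H](/C=C(C)/C([Li])S(=O)(=O)c2ccccc2)OC1 | intermediate
30 | macrocyclic bis-sulfone: (2R,3E,7R,8R,11E) fourteen-membered ring fused to the dihydrofuran, phenylsulfonyl at C5 and C13 (epimer mixture), C17 OTBDPS | CC(C)(C)[Si](c1ccccc1)(c1ccccc1)OCC1=C2CC(S(=O)(=O)c3ccccc3)/C(C)=C/CC[C@@]3(C)O[C@@H]3CC(S(=O)(=O)c3ccccc3)/C(C)=C/[C@H]2OC1 | intermediate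
31 | O-TBDPS-deacetyl-lobophynin B (2R,3E,7R,8R,11E) | CC(C)(C)[Si](c1ccccc1)(c1ccccc1)OCC1=C2CC/C(C)=C/CC[C@@]3(C)O[C@@H]3CC/C(C)=C/[C@H]2OC1 | intermediate
32 | deacetyl-lobophynin B (C17 alcohol) | OCC1=C2CC/C(C)=C/CC[C@@]3(C)O[C@@H]3CC/C(C)=C/[C@H]2OC1 | intermediate
33 | lobophynin B (2R,3E,7R,8R,11E) | CC(=O)OCC1=C2CC/C(C)=C/CC[C@@]3(C)O[C@@H]3CC/C(C)=C/[C@H]2OC1 | target

Total step count: 22. Longest linear sequence: 18 steps (steps 1–12 and 17–22).

Steps most likely to fail

Step 10. What may go wrong: the alkoxide/cation pair may separate, or the copper may deliver the oxygen to the opposite face, so that C2 forms with eroded or wrong configuration; the cation may also be drained by a hydride shift to an aldehyde, by proton loss or by closure at C4. Fallback (sets out from 4, returns at 14): the C2 centre is set by a catalyst and the ring is closed by olefin metathesis. Commercial 2-methylenepropane-1,3-diol is monosilylated (Et3SiCl) to 2-{[(triethylsilyl)oxy]methyl}prop-2-en-1-ol F1 and oxidised (MnO2) to 2-{[(triethylsilyl)oxy]methyl}prop-2-enal F2. An asymmetric Nozaki–Hiyama–Kishi coupling of iodide 4 with F2 (CrCl2 and NiCl2 in catalytic amounts, chiral sulfonamide ligand, Mn, Cp2ZrCl2) gives (3R,4E)-6-[(tert-butyldimethylsilyl)oxy]-5-methyl-2-{[(triethylsilyl)oxy]methyl}hexa-1,4-dien-3-ol F3. The same diol is monosilylated (t-BuPh2SiCl) to 2-{[(tert-butyldiphenylsilyl)oxy]methyl}prop-2-en-1-ol F4 and brominated (CBr4, PPh3) to {[2-(bromomethyl)prop-2-enyl]oxy}(tert-butyl)diphenylsilane F5. Williamson etherification of F3 with F5 (NaH, THF) gives the 2-{[(tert-butyldiphenylsilyl)oxy]methyl}prop-2-enyl ether of F3 F6. Ring-closing metathesis of its two 1,1-disubstituted olefins (second-generation Hoveyda–Grubbs catalyst, toluene, 80 °C) forms the C1=C15 bond and gives 14.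

Step 20. What may go wrong: intermolecular alkylation, decay of the epoxy triflate, proton transfer from the acidic C13–H to the C5 carbanion, loss of the ring oxygen from that carbanion (opening of the dihydrofuran) or attack of surplus base on the γ,δ-epoxy sulfone may outrun or follow ring closure. Fallback (sets out from 24, returns at 31): the two sulfonyl groups are used and discarded one after the other, so the ring is closed on a substrate with a single acidic site. Reductive desulfonylation of 24 (PdCl2(dppp), LiBHEt3) gives the sulfone-free C5,C6-bis-TBS ether F7, and HF·pyridine gives the sulfone-free C5,C6-diol F8. Corey–Kim chlorination gives the C5 allylic chloride F9 and sodium benzenesulfinate the C5 phenylsulfone with free C6 hydroxyl F10. Triflation gives the C6 triflate F11, whose C5-lithio derivative F12 (LiN(SiMe3)2, 0.002 M, −78 °C) closes to the C5-monosulfonyl macrocycle F13. A single desulfonylation then gives 31.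

Step 4. What may go wrong: the conjugated alkenyl substituent with its cis methyl group may compete with the ester in steering the hydropalladation, so that tin is delivered to C2, or the stannane may be lost by protodestannylation. Fallback (sets out from 4, returns at 7): the C1=C2 olefin is built by olefination instead of alkyne hydrometalation. Iodine–lithium exchange on 4 (t-BuLi, Et2O, −78 °C) gives tert-butyl{[(E)-3-lithio-2-methylprop-2-enyl]oxy}dimethylsilane F14, which DMF formylates to (E)-4-[(tert-butyldimethylsilyl)oxy]-3-methylbut-2-enal F15. Horner–Wadsworth–Emmons olefination with methyl bromo[bis(2,2,2-trifluoroethoxy)phosphoryl]acetate (t-BuOK, 18-crown-6, THF, −78 °C), a trifluoroethyl phosphonate that places the ester cis to the aldehyde residue, gives methyl (2E,4E)-2-bromo-6-[(tert-butyldimethylsilyl)oxy]-5-methylhexa-2,4-dienoate F16. Palladium-catalysed stannylation with retention (Pd(PPh3)4, Bu3SnSnBu3, toluene, 90 °C) gives 7.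

Further compounds
F1 | step 10 | 2-{[(triethylsilyl)oxy]methyl}prop-2-en-1-ol | C=C(CO)CO[Si](CC)(CC)CC
F2 | step 10 | 2-{[(triethylsilyl)oxy]methyl}prop-2-enal | C=C(C=O)CO[Si](CC)(CC)CC
F3 | step 10 | (3R,4E)-6-[(tert-butyldimethylsilyl)oxy]-5-methyl-2-{[(triethylsilyl)oxy]methyl}hexa-1,4-dien-3-ol | C=C(CO[Si](CC)(CC)CC)[C@@H](/C=C(C)/CO[Si](C)(C)C(C)(C)C)O
F4 | step 10 | 2-{[(tert-butyldiphenylsilyl)oxy]methyl}prop-2-en-1-ol | C=C(CO)CO[Si](c1ccccc1)(c1ccccc1)C(C)(C)C
F5 | step 10 | {[2-(bromomethyl)prop-2-enyl]oxy}(tert-butyl)diphenylsilane | C=C(CBr)CO[Si](c1ccccc1)(c1ccccc1)C(C)(C)C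
F6 | step 10 | 2-{[(tert-butyldiphenylsilyl)oxy]methyl}prop-2-enyl ether of F3 | C=C(CO[Si](CC)(CC)CC)[C@@H](/C=C(C)/CO[Si](C)(C)C(C)(C)C)OCC(=C)CO[Si](c1ccccc1)(c1ccccc1)C(C)(C)C
F7 | step 20 | sulfone-free C5,C6-bis-TBS ether (24 without the C13 sulfonyl group) | CC(C)(C)[Si](c1ccccc1)(c1ccccc1)OCC1=C(CC/C(C)=C/CC[C@@]2(C)O[C@@H]2CO[Si](C)(C)C(C)(C)C)[C@@H](/C=C(C)/CO[Si](C)(C)C(C)(C)C)OC1
F8 | step 20 | sulfone-free C5,C6-diol | CC(C)(C)[Si](c1ccccc1)(c1ccccc1)OCC1=C(CC/C(C)=C/CC[C@@]2(C)O[C@@H]2CO)[C@@H](/C=C(C)/CO)OC1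
F9 | step 20 | C5 allylic chloride (C6 hydroxyl free) | CC(C)(C)[Si](c1ccccc1)(c1ccccc1)OCC1=C(CC/C(C)=C/CC[C@@]2(C)O[C@@H]2CO)[C@@H](/C=C(C)/CCl)OC1
F10 | step 20 | C5 phenylsulfone with free C6 hydroxyl | CC(C)(C)[Si](c1ccccc1)(c1ccccc1)OCC1=C(CC/C(C)=C/CC[C@@]2(C)O[C@@H]2CO)[C@@H](/C=C(C)/CS(=O)(=O)c2ccccc2)OC1
F11 | step 20 | C6 triflate of F10 | CC(C)(C)[Si](c1ccccc1)(c1ccccc1)OCC1=C(CC/C(C)=C/CC[C@@]2(C)O[C@@H]2COS(=O)(=O)C(F)(F)F)[C@@H](/C=C(C)/CS(=O)(=O)c2ccccc2)OC1
F12 | step 20 | C5-lithio derivative of F11 | CC(C)(C)[Si](c1ccccc1)(c1ccccc1)OCC1=C(CC/C(C)=C/CC[C@@]2(C)O[C@@H]2COS(=O)(=O)C(F)(F)F)[C@@H](/C=C(C)/C([Li])S(=O)(=O)c2ccccc2)OC1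
F13 | step 20 | C5-monosulfonyl macrocycle (31 with phenylsulfonyl at C5) | CC(C)(C)[Si](c1ccccc1)(c1ccccc1)OCC1=C2CC/C(C)=C/CC[C@@]3(C)O[C@@H]3CC(S(=O)(=O)c3ccccc3)/C(C)=C/[C@H]2OC1
F14 | step 4 | tert-butyl{[(E)-3-lithio-2-methylprop-2-enyl]oxy}dimethylsilane | [Li]/C=C(C)/CO[Si](C)(C)C(C)(C)C
F15 | step 4 | (E)-4-[(tert-butyldimethylsilyl)oxy]-3-methylbut-2-enal | O=C/C=C(C)/CO[Si](C)(C)C(C)(C)C
F16 | step 4 | methyl (2E,4E)-2-bromo-6-[(tert-butyldimethylsilyl)oxy]-5-methylhexa-2,4-dienoate | Br/C(C(=O)OC)=C/C=C(C)/CO[Si](C)(C)C(C)(C)C
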